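Readings and results stem from a simulated flask with constants of no real substance.

Product cannot pass the charge: counted as the substrate it holds, it stops at 100%, and that is our first ceiling for violet and for blue.

| flask | substrate | remark | time |
|---|---|---|---|
| delta | 0.11 M | run made earlier |  |
| epsilon | 0.19 M | run made earlier |  |
| eta | 0.18 M | run made earlier |  |
| violet | 0.15 M |  | 50 min |
| blue | 0.25 M |  | 30 min |

| run | time / min | product / % |
|---|---|---|
| delta | 1.33 | 5.9 |
| delta | 4.00 | 13.5 |
| delta | 8.00 | 26.4 |
| delta | 10.0 | 30.5 |
| delta | 15.0 | 41.1 |
| epsilon | 3.00 | 18.1 |
| epsilon | 6.00 | 33.2 |
| epsilon | 10.0 | 44.8 |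
| epsilon | 12.0 | 47.1 |
| epsilon | 15.0 | 56.0 |
| eta | 1.33 | 8.3 |
| eta | 2.50 | 14.2 |
| eta | 4.00 | 22.3 |
| eta | 8.00 | 37.6 |
| eta | 15.0 | 51.4 |

(readings scatter by 1 percentage point)

- percentages count the substrate that a species holds: one product counts as two
- the analysis behind the earlier runs scatters by 1 percentage point, standard deviation
- a reading or a percentage of product counts all its forms, free or not

1. the winner by amount of product, in percent of the substrate charged; "neither" if no more than 2 percentage points parts them (violet / blue / neither)
2. how much product is there at the end, in percent of the substrate charged: violet
3. how much product is there at the end, in percent of the substrate charged: blue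

Follow one substrate molecule. It seems to need a partner, since the epsilon run at 0.19 M reaches 56.0% in 15.0 min, more than the delta run's 41.1% at 0.11 M. So we take its chance of reacting each minute as k[substrate]. We then reckon with the dose, starting [substrate] times time: violet has 7.50 M·min and blue 7.50 M·min. Partners thin as the flask runs, and in second-order kinetics the odds, converted over unconverted, then grow in proportion to the dose. The last readings of the three runs, odds over dose, average k = 0.420 M⁻¹ min⁻¹, so k times dose is 3.15.

Now the bracket. From below, the epsilon run already gave 56.0% at a dose of 2.85 M·min, less than violet's. From above, partners held at their starting number give an exponential survival and 95.7% converted. Thinning closes the gap: odds of 3.15 mean 75.9% for both flasks, which is our figure.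

The forecast says neither, with 75% for violet and 75.5% for blue, and of the two doses it says: “These are identical”. Both values stand inside the bracket, below our figure.

The flasks give 75.4% for violet and 75.4% for blue, so the answer is neither.

    2 substrate → product (k = 0.00340 M⁻¹ s⁻¹)
    crystals ⇌ product, rate k2*(cs2 - [product]) while solid is left; crystals form when [product] > cs2 (solubility = 0.0550 M, k = 0.130 s⁻¹)

At its end blue holds 31.3% as crystals and violet 1.99%, both counted in product, and the limit of solubility of product moves neither answer. Violet's neighbour, charged with 0.037 M for the same 50 min, has a dose of 1.85 M·min, which with our k gives 43.7%; that flask holds 43.0% of product.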